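In a one-step world each electrophile takes one nucleophile and the flask is plain second order, but here every turnover also sets an acid free, and that acid has to land somewhere.

in all of them: electrophile 0.20 M; protic impurity 0.0400 M; solid base 1.00 equiv; time 40 s
- oak: nucleophile 3.90 equiv
- cedar: nucleophile 3.00 equiv
- maple: nucleophile 5.10 equiv

    electrophile + nucleophile → acid set free + target (k1 = 0.10 M⁻¹ s⁻¹)
    acid set free + free base ⇌ salt of the base (K2 = 2400 M⁻¹, k2 = 1.1 M⁻¹ s⁻¹)
    solid base ⇌ free base, rate k3*(cs3 - [free base]) while solid is left; crystals form when [free base] > cs3 (cs3 = 0.080 M, k3 = 0.017 s⁻¹)
    protic impurity + free base → quenched reagent (k4 = 0.13 M⁻¹ s⁻¹)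
    crystals ⇌ target, rate k5*(cs5 - [target]) while solid is left; crystals form when [target] > cs5 (cs5 = 0.20 M, k5 = 0.93 s⁻¹)
    nucleophile + acid set free ⇌ protonated nucleophile, settled at all times (K6 = 420 M⁻¹)

- for target the crystals are counted in
- as a solid, counted per litre of solution: crystals, solid base
- at the start none of the solid base is in solution
- run time (oak): 40 s

* part of the electrophile that has reacted at the end, oak
* part of the electrophile that has reacted at the end, cedar
* part of the electrophile that has reacted at the end, maple
* what raising the equivalents of nucleophile from its lowest to its highest value here does to the part of the electrophile that has reacted (changes below 5 percentage points count as none) (it falls / no change / it rises)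

In the first instants of cedar the nucleophile stands at its full charge, so the electrophile has a half-life of 12 s by step 1 alone, short against the run of 40 s.

In the middle of cedar the acid meets nucleophile in step 6, which is kept at balance. The equilibrium constant of step 6 times the nucleophile at the start is 250, so nearly all of the acid becomes protonated nucleophile, the resting state of the acid, and this form does not enter step 1. Step 1 takes one nucleophile and step 6 takes the bound share of another, which makes 2.00 nucleophiles lost per electrophile turned over, the nucleophile price.

Frozen at that value, the rate is the step 1 constant times electrophile left times nucleophile left, and the nucleophile left is its charge less the price times the turnover. Integrated, this reckoning gives 78.6% reacted at the end of cedar, 88.0% for oak and 94.7% for maple. The freeze holds to the end of cedar: the reckoned 47.7% of nucleophile left still gives a product of 120.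

The forecast gives 92.6% for oak, 85.7% for cedar and 97% for maple, with the trend it rises, and its ground is “the nucleophile consumed one-for-one”. The reckoning above charges 2.00 per turnover instead, and on cedar it stands lower than the forecast.

The flasks give 88.0% for oak, 78.7% for cedar and 94.7% for maple, and the trend is it rises, by 16 percentage points; the forecast stands 7 points above cedar. Cedar ends with 48% of its nucleophile left, which is 1.99 nucleophiles lost per electrophile reacted. The neighbouring flask, cedar with 1.80 equiv of nucleophile, is charged below the price, which makes nucleophile the limiting reagent. Its price of 1.99 gives 57.2% reacted, and that flask gives 57.3%, with 37% of its nucleophile left.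

The constants used here are made up; what happens was integrated by code.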